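**Retrosynthetic overview**
- The target ester comes from a C1 primary alcohol (desilylation, oxidation, esterification). The cyclohexenone ring is not built; it is carried in from 2-methylcyclohexane-1,3-dione.
- The C6 quaternary peroxy carbon comes from axial C-methylation of a cyclic peroxyketal (6-methoxy-1,2-dioxane) through its peroxycarbenium ion, steered by C3 (proposed new step).
- The 1,2-dioxane is the only ring formed, after the full carbon chain is in place: a gem-methoxy hydroperoxide displaces a C3 mesylate (6-exo-tet, inversion).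
- The keto mesylate comes from Fukuyama coupling of thioester fragment C (Evans syn-aldol sets C2 and C3) with the alkylzinc of iodide fragment B.
- Fragment B comes from Stork–Danheiser addition of an alkyllithium (E-alkene from Negishi carboalumination) to vinylogous ester fragment A.

Assumption: the target is read as methyl (2S)-2-[(3S,6R)-…-1,2-dioxan-3-yl]propanoate with a 3E alkene, and compounds 1, 7, 18, 19 and all named reagents are taken as commercial.

**Route**

Step 1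
Reactants: 1 2-methylcyclohexane-1,3-dione
Product: 2 3-(2-methylpropoxy)-2-methylcyclohex-2-en-1-one
Conditions: i-BuOH, TsOH·H2O (cat.), toluene, reflux, Dean–Stark
Reagents that add atoms: 2-methylpropan-1-ol, CC(C)CO
Why: Acid-catalysed vinylogous ester formation on the symmetric dione is driven by azeotropic removal of water.

Step 2
Reactants: 2 3-(2-methylpropoxy)-2-methylcyclohex-2-en-1-one
Product: 4 3-(2-methylpropoxy)-2,6-dimethylcyclohex-2-en-1-one (racemic), via lithium dienolate 3 (not isolated)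
Conditions: LiN(iPr)2, THF, −78 °C; MeI, −78 → 0 °C
Reagents that add atoms: iodomethane, CI
Why: Kinetic deprotonation of the vinylogous ester occurs at C6 and the enolate is methylated by SN2 (Stork–Danheiser alkylation).

Step 3
Reactants: 4 3-(2-methylpropoxy)-2,6-dimethylcyclohex-2-en-1-one
Product: 6 3-(2-methylpropoxy)-2,6,6-trimethylcyclohex-2-en-1-one (ring fragment A), via lithium dienolate 5 (not isolated)
Conditions: LiN(iPr)2, THF, −78 °C; MeI, −78 → 0 °C
Reagents that add atoms: iodomethane, CI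
Why: A second enolate methylation at C6 installs the gem-dimethyl carbon and removes the only stereocentre.

Step 4
Reactants: 7 tert-butyl(but-3-yn-1-yloxy)dimethylsilane
Product: 10 (3E)-6-[(tert-butyldimethylsilyl)oxy]-4-methylhex-3-en-1-ol, via alkenylalane 8 (not isolated), via lithium alanate 9 (not isolated)
Conditions: AlMe3, Cp2ZrCl2 (25 mol %), CH2Cl2, 0 °C → rt; volatiles removed; n-BuLi, THF/hexane, −78 °C; ethylene oxide, −78 → 0 °C
Reagents that add atoms: trimethylaluminium, C[Al](C)C; oxirane, C1CO1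
Why: Negishi zirconium-catalysed carboalumination adds methyl and aluminium syn across the alkyne, and the alkenyl alanate opens ethylene oxide with retention, which fixes the E trisubstituted alkene.

Step 5
Reactants: 10 (3E)-6-[(tert-butyldimethylsilyl)oxy]-4-methylhex-3-en-1-ol
Product: 11 tert-butyl{[(3E)-6-chloro-3-methylhex-3-en-1-yl]oxy}dimethylsilane
Conditions: PPh3, CCl4, CH2Cl2, 40 °C
Reagents that add atoms: tetrachloromethane, ClC(Cl)(Cl)Cl
Why: Appel chlorination of the primary alcohol is neutral and leaves the silyl ether and the alkene untouched.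

Step 6
Reactants: 11 tert-butyl{[(3E)-6-chloro-3-methylhex-3-en-1-yl]oxy}dimethylsilane
Product: 12 (3E)-6-chloro-3-methylhex-3-en-1-ol
Conditions: camphorsulfonic acid (cat.), MeOH, 0 °C → rt
Reagents that add atoms: none
Why: Acid-catalysed methanolysis cleaves the primary silyl ether without touching the alkyl chloride.

Step 7
Reactants: 12 (3E)-6-chloro-3-methylhex-3-en-1-ol
Product: 13 (3E)-6-chloro-1-iodo-3-methylhex-3-ene
Conditions: I2, PPh3, imidazole, CH2Cl2, 0 °C
Reagents that add atoms: iodine, II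
Why: Appel-type iodination (Garegg–Samuelsson conditions) converts the primary alcohol to the iodide by SN2.

Step 8
Reactants: 13 (3E)-6-chloro-1-iodo-3-methylhex-3-ene; 6 3-(2-methylpropoxy)-2,6,6-trimethylcyclohex-2-en-1-one
Product: 16 3-[(3E)-6-chloro-3-methylhex-3-en-1-yl]-2,4,4-trimethylcyclohex-2-en-1-one, via alkyllithium 14 (not isolated), via lithium alkoxide adduct 15 (not isolated)
Conditions: t-BuLi (2.1 equiv), Et2O/pentane, −78 °C; 6, −78 → 0 °C; 1 M HCl, THF, rt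
Reagents that add atoms: water, O
Why: Iodine–lithium exchange is selective over the chloride, and Stork–Danheiser 1,2-addition followed by acidic enol-ether hydrolysis and dehydration places the chain on the ring carbon next to the gem-dimethyl group with the carbonyl transposed.

Step 9
Reactants: 16 3-[(3E)-6-chloro-3-methylhex-3-en-1-yl]-2,4,4-trimethylcyclohex-2-en-1-one
Product: 17 3-[(3E)-6-iodo-3-methylhex-3-en-1-yl]-2,4,4-trimethylcyclohex-2-en-1-one (chain fragment B)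
Conditions: NaI, butan-2-one, 80 °C
Reagents that add atoms: sodium iodide, [Na+].[I-]
Why: Finkelstein exchange on the primary chloride is driven by precipitation of NaCl.

Step 10
Reactants: 18 (4S)-4-benzyl-3-propanoyl-1,3-oxazolidin-2-one; 19 pent-4-enal
Product: 22 (4S)-4-benzyl-3-[(2S,3R)-3-hydroxy-2-methylhept-6-enoyl]-1,3-oxazolidin-2-one, via boron enolate 20 (not isolated), via boron aldolate 21 (not isolated)
Conditions: Bu2BOTf, i-Pr2NEt, CH2Cl2, −78 → 0 °C; 19, −78 → 0 °C; pH 7 buffer, MeOH, 30% H2O2, 0 °C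
Reagents that add atoms: none
Why: Evans syn-aldol reaction: the Z boron enolate reacts through a Zimmerman–Traxler chair on the face dictated by the (S)-benzyl auxiliary, setting C2 (S) and C3 (R) as the syn pair.

Step 11
Reactants: 22 (4S)-4-benzyl-3-[(2S,3R)-3-hydroxy-2-methylhept-6-enoyl]-1,3-oxazolidin-2-one
Product: 23 (2R,3R)-2-methylhept-6-ene-1,3-diol
Conditions: LiBH4, MeOH (1 equiv), Et2O, 0 °C
Reagents that add atoms: none
Why: Reductive cleavage of the imide releases the auxiliary and gives the C1 alcohol without touching either stereocentre (the C2 descriptor changes only through priorities).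

Step 12
Reactants: 23 (2R,3R)-2-methylhept-6-ene-1,3-diol
Product: 24 (2R,3R)-1-[(tert-butyldiphenylsilyl)oxy]-2-methylhept-6-en-3-ol
Conditions: t-BuPh2SiCl, imidazole, CH2Cl2, 0 °C
Reagents that add atoms: tert-butyl(chloro)diphenylsilane, CC(C)(C)[Si](Cl)(c1ccccc1)c1ccccc1
Why: The bulky silyl chloride silylates the primary hydroxyl selectively over the secondary one.

Step 13
Reactants: 24 (2R,3R)-1-[(tert-butyldiphenylsilyl)oxy]-2-methylhept-6-en-3-ol
Product: 25 (2R,3R)-1-[(tert-butyldiphenylsilyl)oxy]-2-methylhept-6-en-3-yl methanesulfonate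
Conditions: MsCl, Et3N, CH2Cl2, 0 °C
Reagents that add atoms: methanesulfonyl chloride, CS(=O)(=O)Cl
Why: Mesylation proceeds with retention at C3 and installs the leaving group for the later invertive peroxide displacement.

Step 14
Reactants: 25 (2R,3R)-1-[(tert-butyldiphenylsilyl)oxy]-2-methylhept-6-en-3-yl methanesulfonate
Product: 27 (2R,3R)-1-[(tert-butyldiphenylsilyl)oxy]-2-methyl-6-oxohexan-3-yl methanesulfonate, via ozonide 26 (not isolated)
Conditions: O3, CH2Cl2, −78 °C; PPh3, −78 °C → rt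
Reagents that add atoms: ozone, [O-][O+]=O
Why: Ozonolysis with reductive work-up cleaves the only alkene present at this stage to the aldehyde.

Step 15
Reactants: 27 (2R,3R)-1-[(tert-butyldiphenylsilyl)oxy]-2-methyl-6-oxohexan-3-yl methanesulfonate
Product: 28 (4R,5R)-6-[(tert-butyldiphenylsilyl)oxy]-5-methyl-4-[(methylsulfonyl)oxy]hexanoic acid
Conditions: NaClO2, NaH2PO4, 2-methylbut-2-ene, t-BuOH/H2O, 0 °C → rt
Reagents that add atoms: sodium chlorite, [Na+].[O-]Cl=O
Why: Pinnick oxidation takes the aldehyde to the acid in weakly acidic buffer, where the mesylate and silyl ether are stable.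

Step 16
Reactants: 28 (4R,5R)-6-[(tert-butyldiphenylsilyl)oxy]-5-methyl-4-[(methylsulfonyl)oxy]hexanoic acid
Product: 29 S-ethyl (4R,5R)-6-[(tert-butyldiphenylsilyl)oxy]-5-methyl-4-[(methylsulfonyl)oxy]hexanethioate (aldol fragment C)
Conditions: EtSH, DCC, DMAP (cat.), CH2Cl2, 0 °C
Reagents that add atoms: ethanethiol, CCS
Why: Steglich-type thioesterification activates the acid quickly at 0 °C, before the carboxylate can lactonise onto the mesylate.

Step 17
Reactants: 17 3-[(3E)-6-iodo-3-methylhex-3-en-1-yl]-2,4,4-trimethylcyclohex-2-en-1-one; 29 S-ethyl (4R,5R)-6-[(tert-butyldiphenylsilyl)oxy]-5-methyl-4-[(methylsulfonyl)oxy]hexanethioate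
Product: 31 (2R,3R,9E)-1-[(tert-butyldiphenylsilyl)oxy]-2,10-dimethyl-6-oxo-12-(2,6,6-trimethyl-3-oxocyclohex-1-en-1-yl)dodec-9-en-3-yl methanesulfonate, via alkylzinc iodide 30 (not isolated)
Conditions: Zn dust (BrCH2CH2Br, Me3SiCl activation), THF, 40 °C; 29, PdCl2(PPh3)2 (5 mol %), toluene, rt
Reagents that add atoms: none
Why: Fukuyama coupling: the alkylzinc iodide tolerates the enone, and palladium-catalysed acyl substitution of the thioester gives the C6 ketone under neutral conditions that spare the mesylate and silyl ether.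

Step 18
Reactants: 31 (2R,3R,9E)-1-[(tert-butyldiphenylsilyl)oxy]-2,10-dimethyl-6-oxo-12-(2,6,6-trimethyl-3-oxocyclohex-1-en-1-yl)dodec-9-en-3-yl methanesulfonate
Product: 32 (2R,3R,9E)-1-[(tert-butyldiphenylsilyl)oxy]-6-hydroperoxy-6-methoxy-2,10-dimethyl-12-(2,6,6-trimethyl-3-oxocyclohex-1-en-1-yl)dodec-9-en-3-yl methanesulfonate (both C6 epimers)
Conditions: urea·H2O2, Sc(OTf)3 (10 mol %), MeOH, rt
Reagents that add atoms: methanol, CO; hydrogen peroxide (supplied as its urea adduct), OO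
Why: Lewis acid-catalysed perhydrolysis and ketalisation converts the unhindered C6 ketone into the gem-methoxy hydroperoxide, while the hindered conjugated ring ketone does not react.

Step 19
Reactants: 32 (2R,3R,9E)-1-[(tert-butyldiphenylsilyl)oxy]-6-hydroperoxy-6-methoxy-2,10-dimethyl-12-(2,6,6-trimethyl-3-oxocyclohex-1-en-1-yl)dodec-9-en-3-yl methanesulfonate
Product: 33 (3S)-3-{(2R)-1-[(tert-butyldiphenylsilyl)oxy]propan-2-yl}-6-methoxy-6-[(3E)-4-methyl-6-(2,6,6-trimethyl-3-oxocyclohex-1-en-1-yl)hex-3-en-1-yl]-1,2-dioxane (both C6 epimers)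
Conditions: KOt-Bu (1.0 equiv), 18-crown-6, toluene, 0 °C
Reagents that add atoms: none
Why: The weakly basic, strongly nucleophilic hydroperoxide anion displaces the secondary mesylate in an intramolecular 6-exo-tet SN2 reaction, closing the 1,2-dioxane with inversion at C3 (R to S).

Step 20
Reactants: 33 (3S)-3-{(2R)-1-[(tert-butyldiphenylsilyl)oxy]propan-2-yl}-6-methoxy-6-[(3E)-4-methyl-6-(2,6,6-trimethyl-3-oxocyclohex-1-en-1-yl)hex-3-en-1-yl]-1,2-dioxane
Product: 35 tert-butyl{(2R)-2-[(3S,6R)-6-methyl-6-[(3E)-4-methyl-6-(2,6,6-trimethyl-3-oxocyclohex-1-en-1-yl)hex-3-en-1-yl]-1,2-dioxan-3-yl]propoxy}diphenylsilane, via peroxycarbenium triflate 34 (not isolated)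
Conditions: AlMe3 (3 equiv), CH2Cl2, −78 °C; Me3SiOTf (1.2 equiv), −78 → −40 °C
Reagents that add atoms: trimethylaluminium, C[Al](C)C
Why: Proposed new method: Me3SiOTf removes the exocyclic methoxy group (the more basic ether oxygen) to give the six-membered peroxycarbenium ion 34, whose half-chair holds the C3 side chain pseudo-equatorial, and AlMe3 delivers methyl along the axial trajectory that leads directly to the chair, so the methyl ends up axial and cis to the C3 substituent (6R) with the long chain equatorial, both C6 epimers of 33 converging on the same ion; the closest known reaction types are Lewis acid-mediated allylation of peroxyketals through peroxycarbenium ions and axial AlMe3 methylation of cyclic methyl ketals through oxocarbenium ions, while transfer of a simple alkyl group from an organometallic to a peroxycarbenium ion has not been shown.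

Step 21
Reactants: 35 tert-butyl{(2R)-2-[(3S,6R)-6-methyl-6-[(3E)-4-methyl-6-(2,6,6-trimethyl-3-oxocyclohex-1-en-1-yl)hex-3-en-1-yl]-1,2-dioxan-3-yl]propoxy}diphenylsilane
Product: 36 (2R)-2-[(3S,6R)-6-methyl-6-[(3E)-4-methyl-6-(2,6,6-trimethyl-3-oxocyclohex-1-en-1-yl)hex-3-en-1-yl]-1,2-dioxan-3-yl]propan-1-ol
Conditions: Bu4NF, AcOH, THF, 0 °C → rt
Reagents that add atoms: none
Why: Buffered fluoride desilylation frees the primary alcohol without affecting the dialkyl peroxide.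

Step 22
Reactants: 36 (2R)-2-[(3S,6R)-6-methyl-6-[(3E)-4-methyl-6-(2,6,6-trimethyl-3-oxocyclohex-1-en-1-yl)hex-3-en-1-yl]-1,2-dioxan-3-yl]propan-1-ol
Product: 38 (2S)-2-[(3S,6R)-6-methyl-6-[(3E)-4-methyl-6-(2,6,6-trimethyl-3-oxocyclohex-1-en-1-yl)hex-3-en-1-yl]-1,2-dioxan-3-yl]propanoic acid, via aldehyde 37 (not isolated)
Conditions: TEMPO (20 mol %), PhI(OAc)2 (2.5 equiv), MeCN/H2O, rt
Reagents that add atoms: water, O
Why: Oxoammonium oxidation of the primary alcohol through the aldehyde hydrate to the acid is non-basic, so C2 is not epimerised and the O–O bond and alkenes are left alone.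

Step 23
Reactants: 38 (2S)-2-[(3S,6R)-6-methyl-6-[(3E)-4-methyl-6-(2,6,6-trimethyl-3-oxocyclohex-1-en-1-yl)hex-3-en-1-yl]-1,2-dioxan-3-yl]propanoic acid
Product: 39 methyl (2S)-2-[(3S,6R)-6-methyl-6-[(3E)-4-methyl-6-(2,6,6-trimethyl-3-oxocyclohex-1-en-1-yl)hex-3-en-1-yl]-1,2-dioxan-3-yl]propanoate
Conditions: Me3SiCHN2, MeOH/toluene, 0 °C
Reagents that add atoms: (trimethylsilyl)diazomethane, C[Si](C)(C)C=[N+]=[N-]
Why: Diazoalkane O-methylation of the acid is neutral and does not enolise the ester next to the peroxide.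

**Compound list**

1 | 2-methylcyclohexane-1,3-dione | CC1C(=O)CCCC1=O | starting material
2 | 3-(2-methylpropoxy)-2-methylcyclohex-2-en-1-one | CC1=C(OCC(C)C)CCCC1=O | intermediate
3 | lithium 5-(2-methylpropoxy)-6-methylcyclohexa-1,5-dien-1-olate | [Li+].[O-]C1=CCCC(OCC(C)C)=C1C | intermediate
4 | 3-(2-methylpropoxy)-2,6-dimethylcyclohex-2-en-1-one (racemic) | CC1CCC(OCC(C)C)=C(C)C1=O | intermediate
5 | lithium 5-(2-methylpropoxy)-2,6-dimethylcyclohexa-1,5-dien-1-olate | [Li+].[O-]C1=C(C)CCC(OCC(C)C)=C1C | intermediate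
6 | 3-(2-methylpropoxy)-2,6,6-trimethylcyclohex-2-en-1-one (ring fragment A) | CC1=C(OCC(C)C)CCC(C)(C)C1=O | intermediate
7 | tert-butyl(but-3-yn-1-yloxy)dimethylsilane | C#CCCO[Si](C)(C)C(C)(C)C | starting material
8 | {(1E)-4-[(tert-butyldimethylsilyl)oxy]-2-methylbut-1-en-1-yl}dimethylalane | C[Al](C)/C=C(\C)CCO[Si](C)(C)C(C)(C)C | intermediate
9 | lithium butyl{(1E)-4-[(tert-butyldimethylsilyl)oxy]-2-methylbut-1-en-1-yl}dimethylalanate | [Li+].CCCC[Al-](C)(C)/C=C(\C)CCO[Si](C)(C)C(C)(C)C | intermediate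
10 | (3E)-6-[(tert-butyldimethylsilyl)oxy]-4-methylhex-3-en-1-ol | OCC/C=C(\C)CCO[Si](C)(C)C(C)(C)C | intermediate
11 | tert-butyl{[(3E)-6-chloro-3-methylhex-3-en-1-yl]oxy}dimethylsilane | ClCC/C=C(\C)CCO[Si](C)(C)C(C)(C)C | intermediate
12 | (3E)-6-chloro-3-methylhex-3-en-1-ol | ClCC/C=C(\C)CCO | intermediate
13 | (3E)-6-chloro-1-iodo-3-methylhex-3-ene | ClCC/C=C(\C)CCI | intermediate
14 | [(3E)-6-chloro-3-methylhex-3-en-1-yl]lithium | ClCC/C=C(\C)CC[Li] | intermediate
15 | lithium 1-[(3E)-6-chloro-3-methylhex-3-en-1-yl]-3-(2-methylpropoxy)-2,6,6-trimethylcyclohex-2-en-1-olate (racemic) | ClCC/C=C(\C)CCC1([O-])C(C)=C(OCC(C)C)CCC1(C)C.[Li+] | intermediate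
16 | 3-[(3E)-6-chloro-3-methylhex-3-en-1-yl]-2,4,4-trimethylcyclohex-2-en-1-one | ClCC/C=C(\C)CCC1=C(C)C(=O)CCC1(C)C | intermediate
17 | 3-[(3E)-6-iodo-3-methylhex-3-en-1-yl]-2,4,4-trimethylcyclohex-2-en-1-one (chain fragment B) | ICC/C=C(\C)CCC1=C(C)C(=O)CCC1(C)C | intermediate
18 | (4S)-4-benzyl-3-propanoyl-1,3-oxazolidin-2-one | CCC(=O)N1[C@@H](Cc2ccccc2)COC1=O | starting material
19 | pent-4-enal | C=CCCC=O | starting material
20 | dibutylboron (Z)-enolate of 18 | C/C=C(\OB(CCCC)CCCC)N1[C@@H](Cc2ccccc2)COC1=O | intermediate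
21 | dibutylboron aldolate of 22 | O=C(N1[C@@H](Cc2ccccc2)COC1=O)[C@@H](C)[C@H](OB(CCCC)CCCC)CCC=C | intermediate
22 | (4S)-4-benzyl-3-[(2S,3R)-3-hydroxy-2-methylhept-6-enoyl]-1,3-oxazolidin-2-one | O=C(N1[C@@H](Cc2ccccc2)COC1=O)[C@@H](C)[C@H](O)CCC=C | intermediate
23 | (2R,3R)-2-methylhept-6-ene-1,3-diol | OC[C@@H](C)[C@H](O)CCC=C | intermediate
24 | (2R,3R)-1-[(tert-butyldiphenylsilyl)oxy]-2-methylhept-6-en-3-ol | CC(C)(C)[Si](c1ccccc1)(c2ccccc2)OC[C@@H](C)[C@H](O)CCC=C | intermediate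
25 | (2R,3R)-1-[(tert-butyldiphenylsilyl)oxy]-2-methylhept-6-en-3-yl methanesulfonate | CC(C)(C)[Si](c1ccccc1)(c2ccccc2)OC[C@@H](C)[C@H](OS(C)(=O)=O)CCC=C | intermediate
26 | ozonide of 25: (2R,3R)-1-[(tert-butyldiphenylsilyl)oxy]-2-methyl-5-(1,2,4-trioxolan-3-yl)pentan-3-yl methanesulfonate (both epimers at the trioxolane carbon) | CC(C)(C)[Si](c1ccccc1)(c2ccccc2)OC[C@@H](C)[C@H](OS(C)(=O)=O)CCC3OCOO3 | intermediate
27 | (2R,3R)-1-[(tert-butyldiphenylsilyl)oxy]-2-methyl-6-oxohexan-3-yl methanesulfonate | CC(C)(C)[Si](c1ccccc1)(c2ccccc2)OC[C@@H](C)[C@H](OS(C)(=O)=O)CCC=O | intermediate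
28 | (4R,5R)-6-[(tert-butyldiphenylsilyl)oxy]-5-methyl-4-[(methylsulfonyl)oxy]hexanoic acid | CC(C)(C)[Si](c1ccccc1)(c2ccccc2)OC[C@@H](C)[C@H](OS(C)(=O)=O)CCC(=O)O | intermediate
29 | S-ethyl (4R,5R)-6-[(tert-butyldiphenylsilyl)oxy]-5-methyl-4-[(methylsulfonyl)oxy]hexanethioate (aldol fragment C) | CC(C)(C)[Si](c1ccccc1)(c2ccccc2)OC[C@@H](C)[C@H](OS(C)(=O)=O)CCC(=O)SCC | intermediate
30 | {(3E)-4-methyl-6-(2,6,6-trimethyl-3-oxocyclohex-1-en-1-yl)hex-3-en-1-yl}zinc iodide | I[Zn]CC/C=C(\C)CCC1=C(C)C(=O)CCC1(C)C | intermediate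
31 | (2R,3R,9E)-1-[(tert-butyldiphenylsilyl)oxy]-2,10-dimethyl-6-oxo-12-(2,6,6-trimethyl-3-oxocyclohex-1-en-1-yl)dodec-9-en-3-yl methanesulfonate | CC(C)(C)[Si](c1ccccc1)(c2ccccc2)OC[C@@H](C)[C@H](OS(C)(=O)=O)CCC(=O)CC/C=C(\C)CCC3=C(C)C(=O)CCC3(C)C | intermediate
32 | (2R,3R,9E)-1-[(tert-butyldiphenylsilyl)oxy]-6-hydroperoxy-6-methoxy-2,10-dimethyl-12-(2,6,6-trimethyl-3-oxocyclohex-1-en-1-yl)dodec-9-en-3-yl methanesulfonate (both C6 epimers) | CC(C)(C)[Si](c1ccccc1)(c2ccccc2)OC[C@@H](C)[C@H](OS(C)(=O)=O)CCC(OC)(OO)CC/C=C(\C)CCC3=C(C)C(=O)CCC3(C)C | intermediate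
33 | (3S)-3-{(2R)-1-[(tert-butyldiphenylsilyl)oxy]propan-2-yl}-6-methoxy-6-[(3E)-4-methyl-6-(2,6,6-trimethyl-3-oxocyclohex-1-en-1-yl)hex-3-en-1-yl]-1,2-dioxane (both C6 epimers) | CC(C)(C)[Si](c1ccccc1)(c2ccccc2)OC[C@@H](C)[C@@H]3CCC(OC)(CC/C=C(\C)CCC4=C(C)C(=O)CCC4(C)C)OO3 | intermediate
34 | cyclic peroxycarbenium triflate: 33 without its methoxide, C6=O1(+) inside the dioxane ring, (3S), side chain (2R) | CC(C)(C)[Si](c1ccccc1)(c2ccccc2)OC[C@@H](C)[C@@H]3CCC(CC/C=C(\C)CCC4=C(C)C(=O)CCC4(C)C)=[O+]O3.[O-]S(=O)(=O)C(F)(F)F | intermediate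
35 | tert-butyl{(2R)-2-[(3S,6R)-6-methyl-6-[(3E)-4-methyl-6-(2,6,6-trimethyl-3-oxocyclohex-1-en-1-yl)hex-3-en-1-yl]-1,2-dioxan-3-yl]propoxy}diphenylsilane | CC(C)(C)[Si](c1ccccc1)(c2ccccc2)OC[C@@H](C)[C@@H]3CC[C@@](C)(CC/C=C(\C)CCC4=C(C)C(=O)CCC4(C)C)OO3 | intermediate
36 | (2R)-2-[(3S,6R)-6-methyl-6-[(3E)-4-methyl-6-(2,6,6-trimethyl-3-oxocyclohex-1-en-1-yl)hex-3-en-1-yl]-1,2-dioxan-3-yl]propan-1-ol | OC[C@@H](C)[C@@H]1CC[C@@](C)(CC/C=C(\C)CCC2=C(C)C(=O)CCC2(C)C)OO1 | intermediate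
37 | (2S)-2-[(3S,6R)-6-methyl-6-[(3E)-4-methyl-6-(2,6,6-trimethyl-3-oxocyclohex-1-en-1-yl)hex-3-en-1-yl]-1,2-dioxan-3-yl]propanal | O=C[C@@H](C)[C@@H]1CC[C@@](C)(CC/C=C(\C)CCC2=C(C)C(=O)CCC2(C)C)OO1 | intermediate
38 | (2S)-2-[(3S,6R)-6-methyl-6-[(3E)-4-methyl-6-(2,6,6-trimethyl-3-oxocyclohex-1-en-1-yl)hex-3-en-1-yl]-1,2-dioxan-3-yl]propanoic acid | OC(=O)[C@@H](C)[C@@H]1CC[C@@](C)(CC/C=C(\C)CCC2=C(C)C(=O)CCC2(C)C)OO1 | intermediate
39 | methyl (2S)-2-[(3S,6R)-6-methyl-6-[(3E)-4-methyl-6-(2,6,6-trimethyl-3-oxocyclohex-1-en-1-yl)hex-3-en-1-yl]-1,2-dioxan-3-yl]propanoate | COC(=O)[C@@H](C)[C@@H]1CC[C@@](C)(CC/C=C(\C)CCC2=C(C)C(=O)CCC2(C)C)OO1 | target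

**Totals and risk**

Total step count: 23.
Longest linear sequence: 14 steps (steps 10 to 23, from 18 and 19).

Steps most likely to fail:

Step 20 (proposed new peroxycarbenium methylation; the ion may fragment, or the ring C–O bond may ionise instead of the methoxy group). Fallback with known chemistry, setting out from 31 and coming back at 35. Ketone 31 is methylenated at C6 with the Lombardo reagent (Zn, CH2Br2, TiCl4, THF/CH2Cl2), which is non-basic and leaves the mesylate and the hindered ring enone alone. This gives (2R,3R,9E)-1-[(tert-butyldiphenylsilyl)oxy]-2,10-dimethyl-6-methylidene-12-(2,6,6-trimethyl-3-oxocyclohex-1-en-1-yl)dodec-9-en-3-yl methanesulfonate F1. Mukaiyama–Isayama hydroperoxysilylation of the 1,1-disubstituted alkene (O2, Et3SiH, cobalt bis(2,2,6,6-tetramethylheptane-3,5-dionate) Co(C11H19O2)2 (cat.), ClCH2CH2Cl, rt) gives the tertiary triethylsilyl peroxide F2 as both C6 epimers. K2CO3 in MeOH removes the silyl group to give the tertiary hydroperoxide F3. KOt-Bu/18-crown-6 in toluene then closes the ring by the same invertive displacement at C3, giving 35 together with its (3S,6S) epimer F4, and the two are separated by HPLC. This path gives no control at C6 and replaces steps 18 to 20.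

Step 19 (ring closure on a beta-branched secondary mesylate; E2 elimination or base-induced peroxide fragmentation may compete). Fallback setting out from 31 and coming back at 33; it also bypasses step 18. Ketone 31 is converted with HC(OMe)3 and camphorsulfonic acid (cat.) in MeOH into the C6 dimethyl ketal F5, which can no longer enolise toward the mesylate. The mesylate is displaced with inversion by 2-methoxypropan-2-yl hydroperoxide and CsOH·H2O in DMF to give the (3S) peroxyketal F6. Camphorsulfonic acid in MeOH then unmasks the secondary hydroperoxide, which closes onto the C6 ketal carbon by trans-ketalisation to give 33. The C3–O bond is thus made first and intermolecularly, and the ring is closed at C6 instead of C3.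

Step 17 (zinc insertion next to an enone and coupling with a thioester that carries a mesylate). Fallback setting out from 17 and 27 and coming back at 31. Iodide 17 and aldehyde 27 are joined by a cobalt-catalysed alkylchromium addition (CrCl2, cobalt phthalocyanine Co(C32H16N8) (cat.), DMF, rt), which is aldehyde-selective and tolerates the enone and the mesylate. This gives the C6 carbinol F7 as both C6 epimers, and Dess–Martin periodinane (NaHCO3, CH2Cl2, 0 °C) oxidises F7 to 31. Steps 15 and 16 are then not needed.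

**Further compounds**

F1 | step 20 | (2R,3R,9E)-1-[(tert-butyldiphenylsilyl)oxy]-2,10-dimethyl-6-methylidene-12-(2,6,6-trimethyl-3-oxocyclohex-1-en-1-yl)dodec-9-en-3-yl methanesulfonate | CC(C)(C)[Si](c1ccccc1)(c2ccccc2)OC[C@@H](C)[C@H](OS(C)(=O)=O)CCC(=C)CC/C=C(\C)CCC3=C(C)C(=O)CCC3(C)C
F2 | step 20 | (2R,3R,9E)-1-[(tert-butyldiphenylsilyl)oxy]-2,6,10-trimethyl-6-[(triethylsilyl)peroxy]-12-(2,6,6-trimethyl-3-oxocyclohex-1-en-1-yl)dodec-9-en-3-yl methanesulfonate (both C6 epimers) | CC(C)(C)[Si](c1ccccc1)(c2ccccc2)OC[C@@H](C)[C@H](OS(C)(=O)=O)CCC(C)(OO[Si](CC)(CC)CC)CC/C=C(\C)CCC3=C(C)C(=O)CCC3(C)C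
F3 | step 20 | (2R,3R,9E)-1-[(tert-butyldiphenylsilyl)oxy]-6-hydroperoxy-2,6,10-trimethyl-12-(2,6,6-trimethyl-3-oxocyclohex-1-en-1-yl)dodec-9-en-3-yl methanesulfonate (both C6 epimers) | CC(C)(C)[Si](c1ccccc1)(c2ccccc2)OC[C@@H](C)[C@H](OS(C)(=O)=O)CCC(C)(OO)CC/C=C(\C)CCC3=C(C)C(=O)CCC3(C)C
F4 | step 20 | tert-butyl{(2R)-2-[(3S,6S)-6-methyl-6-[(3E)-4-methyl-6-(2,6,6-trimethyl-3-oxocyclohex-1-en-1-yl)hex-3-en-1-yl]-1,2-dioxan-3-yl]propoxy}diphenylsilane | CC(C)(C)[Si](c1ccccc1)(c2ccccc2)OC[C@@H](C)[C@@H]3CC[C@](C)(CC/C=C(\C)CCC4=C(C)C(=O)CCC4(C)C)OO3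
F5 | step 19 | (2R,3R,9E)-1-[(tert-butyldiphenylsilyl)oxy]-6,6-dimethoxy-2,10-dimethyl-12-(2,6,6-trimethyl-3-oxocyclohex-1-en-1-yl)dodec-9-en-3-yl methanesulfonate | CC(C)(C)[Si](c1ccccc1)(c2ccccc2)OC[C@@H](C)[C@H](OS(C)(=O)=O)CCC(OC)(OC)CC/C=C(\C)CCC3=C(C)C(=O)CCC3(C)C
F6 | step 19 | 3-[(3E,10S,11R)-12-[(tert-butyldiphenylsilyl)oxy]-7,7-dimethoxy-10-[(2-methoxypropan-2-yl)peroxy]-3,11-dimethyldodec-3-en-1-yl]-2,4,4-trimethylcyclohex-2-en-1-one | CC(C)(C)[Si](c1ccccc1)(c2ccccc2)OC[C@@H](C)[C@@H](OOC(C)(C)OC)CCC(OC)(OC)CC/C=C(\C)CCC3=C(C)C(=O)CCC3(C)C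
F7 | step 17 | (2R,3R,9E)-1-[(tert-butyldiphenylsilyl)oxy]-6-hydroxy-2,10-dimethyl-12-(2,6,6-trimethyl-3-oxocyclohex-1-en-1-yl)dodec-9-en-3-yl methanesulfonate (both C6 epimers) | CC(C)(C)[Si](c1ccccc1)(c2ccccc2)OC[C@@H](C)[C@H](OS(C)(=O)=O)CCC(O)CC/C=C(\C)CCC3=C(C)C(=O)CCC3(C)C
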